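The data were computed for an exercise; scatter was added.

I count in minutes: the time starting material takes to halve under a given partner charge.

in all of them: starting material 20 mM
- dusk: partner 1.5 equiv; temperature −5 °C; run made earlier
- noon: partner 2.4 equiv; temperature 10 °C; run made earlier
- amber: partner 1.10 equiv; temperature 0 °C; time 6.0 min
- red: partner 1.10 equiv; temperature 20 °C; time 6.0 min

| run | time / min | mono adduct / % | double product / % | starting material / % |
|---|---|---|---|---|
| dusk | 0.500 | 2.1 | 0 | 98.4 |
| dusk | 0.667 | 3.6 | 0.5 | 97.1 |
| dusk | 1.00 | 5.6 | 0.3 | 94.4 |
| dusk | 1.50 | 6.5 | 0 | 92.9 |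
| dusk | 2.50 | 11.8 | 0.5 | 89.0 |
| dusk | 4.00 | 16.9 | 0.7 | 82.9 |
| dusk | 6.00 | 23.6 | 1.3 | 75.8 |
| noon | 0.200 | 6.4 | 0.1 | 93.0 |
| noon | 0.667 | 20.3 | 1.0 | 79.3 |
| noon | 1.00 | 26.1 | 2.3 | 70.8 |
| noon | 1.50 | 35.5 | 3.1 | 60.8 |
| noon | 2.50 | 45.3 | 7.9 | 47.2 |
| noon | 3.00 | 48.8 | 9.5 | 41.9 |
| noon | 4.00 | 53.3 | 13.0 | 32.5 |

(each reading ± 0.5 percentage points)

- which of these there is most of at the end, counted by the starting material in it, amber (starting material / mono adduct / double product)
- which of these there is most of at the end, counted by the starting material in it, red (starting material / mono adduct / double product)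
- amount of the one of these that there is most of at the end, in percent of the starting material charged, amber
- amount of the one of these that there is most of at the end, in percent of the starting material charged, red



Dusk loses starting material down to 75.8% in 6.00 min, which means halving every 15.0 min at 1.5 equiv. Noon reaches 79.3% at 0.667 min, which means halving every 1.99 min at 2.4 equiv. I take the rate as proportional to partner and scale both readings to 1.10 equiv:

at −5 °C: 20.5 min
at 10 °C: 4.35 min

The first of these is the charged half-life h, the time in which starting material halves if partner stays at its charge, a pseudo-first-order view. Between the two runs h shrinks by a factor of 4.71. I let that factor act evenly per degree, which gives: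

amber: h = 12.2 min
red: h = 1.55 min

Taken straight, red would keep 6.83% after 6.0 min. That is the weak link, because h in red is shorter than the time, and partner, charged at 1.10 equiv, falls along with starting material. With the two falling together, the fraction left after time t is

L = 1/(1 + ln(2)·t/h)

so I reckon that amber keeps 74.6% and red keeps 27.1%. Noon's last reading puts 80.4% of the converted material in mono adduct. Carrying that share over to red, I reckon 58.6% mono adduct there, more than its starting material, and in amber I reckon more starting material left than converted.

The forecast names starting material at 73% for amber and, by “stepwise integration”, mono adduct at 55% for red, the latter lower than my mono adduct.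

The flask gives starting material at 72.8% in amber and mono adduct at 49.6% in red.

    starting material + partner → mono adduct + released group (k = 0.0480 M⁻¹ s⁻¹, Ea = 63.0 kJ mol⁻¹)
    partner + mono adduct → double product + released group (k = 0.0180 M⁻¹ s⁻¹, Ea = 61.0 kJ mol⁻¹)
    partner → decomposed reagent (k = 1.30 × 10⁻⁴ s⁻¹, Ea = 94.0 kJ mol⁻¹)
    (constants at 0 °C)

In red, 41% of the starting material is left, more than my reckoned 27.1%, against 9.2% of the charged partner, and 6.18 mM of decomposed reagent stands. At 6.00 min in red, the first step uses partner 1.2 times as fast as decomposition does. For the neighbour flask like red kept at −5 °C, h = 20.5 min gives L = 83.1%, and that flask holds 81.6% starting material.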